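## The problem

Hansforester J (24) is an open-chain oligoester. Two 5-[(R)-2-hydroxypropyl]resorcinol units (rings A and C) and two (R)-3-hydroxybutanoate units (fragments B and D) are joined in the order A–B–C–D by two alkyl ester bonds and one benzoate bond. No ring is fused or bridged, so the task is to make two arenes and to form three esters in the right order.

The four stereocentres are all R-configured methyl carbinols. Each is separated from the next by an ester or an arene, so none can control another; each must be bought and carried through with retention.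

The benzoate carbon of ring C sits between a hydroxyl (C2) and the side chain (C6). Acids of this kind resist acyl substitution by a secondary alcohol. Fragment B is a β-aroyloxy ester and can lose the arenecarboxylate by E1cB elimination under base. All three esters can transesterify, and the free resorcinols are nucleophilic and oxidisable, so they should be unmasked last.

The structure offers two simplifications. The halves A–B and C–D are the same (R)-1-arylpropan-2-yl (R)-3-hydroxybutanoate, and ring C is ring A plus one carboxyl carbon at C2. Ring A carries the chain on C1, oxygen on C3 and C5 and hydrogen on C2, C4 and C6. In this pattern C1, C2, C5 and C6 can come from a 3-alkylcyclobut-2-enone and C3 and C4 from an oxygen-substituted ethyne.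

## Retrosynthesis

**Unmasking.** Target 24 is traced to its pentasilyl ether 23 (four aryl triisopropylsilyl ethers, one alkyl tert-butyldimethylsilyl ether). Only O–Si bonds are cut. A single buffered fluoride treatment is asked to free five hydroxyls without eliminating the β-aroyloxy ester.

**Central benzoate.** In 23 the aryl–carbonyl bond and the acyl–oxygen bond of the ring C benzoate are cut together. This leads to aryl iodide 21, carbon monoxide 22 and secondary alcohol 20. Cutting one of the alkyl esters instead would leave the hindered benzoate to be made by acyl substitution and would give two unlike halves. The carbonylative cut attaches the alcohol oxygen to an aroylpalladium species, leaves the carbinol centre untouched (retention), and makes both partners derivatives of one monomer.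

**One monomer, two roles.** Iodide 21 and alcohol 20 both come from bis(triisopropylsilyl) ether 19. Ring iodination gives 21, and selective loss of the alkyl silyl ether gives 20. With two identical aryl silyl ethers, C2 and C6 of the ring are equivalent and C4 is shielded by both, so iodination should give one product. Compound 19 is the silylation product of phenol 18.

**Ring A (key disconnection).** In 18 the ring bonds C2–C3 and C4–C5 are cut and the C5–C6 bond is traced to the C1–C4 bond of a cyclobutenone. This gives cyclobutenone 9, which already carries the complete chiral ester chain, and (triisopropylsilyloxy)ethyne 13. The cut removes the whole arene and leaves only acyclic and four-membered precursors. The forward reaction is neutral and thermal, so the esters, the silyl ether and both stereocentres are not at risk. A silyl ynol ether is preferred to an alkyl one because the resulting aryl ether falls to fluoride at the end, and the bulk of triisopropylsilyl slows the 1,3-shift to a silylketene.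

**Cyclobutenone.** Compound 9 comes from dichlorocyclobutenone 8 by zinc reduction. Compound 8 comes from terminal alkyne 5 and dichloroketene 7, made in the flask from trichloroacetyl chloride 6. The regiochemistry places the alkyne substituent on C3, as ring A requires.

**Chain and alkyne.** Ester 5 is cut at the acyl–oxygen bond into (R)-pent-4-yn-2-ol 4 and silylated acid 3. Acid 3 comes from methyl (R)-3-hydroxybutanoate 1 by way of silyl ether 2. Alkyne 13 is traced to acetylene 10 through lithium acetylide 11 and lithium ethynolate 12. All four stereocentres of 24 thus come from 1 and 4, each used in both halves.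

## Roads not taken

**Alternative 1:** The central benzoate is cut exactly as above, but the monomer is made from a purchased 3,5-dioxygenated arene protected as benzyl ethers. In the forward key step the 2-iodo monomer A2, carbon monoxide and the hydroxy monomer A3 couple with Pd(OAc)2 and Xantphos to give the tetrabenzyl silyl ether A1. Its merits are real. The arene is bought, so the dichloroketene sequence, the ynol ether and the benzannulation are not needed. The monomer is reached in fewer steps, and benzyl ethers are inert to the amine base at 80 °C. Its weak points are modest: the end needs hydrogenolysis of four benzyl ethers as well as a desilylation, and the aryl–chain bond has to be made by an organometallic step. For this target alone Alternative 1 is the shorter and more routine road, and its key step is the same reaction as step 11 here. The chosen plan sets three things against it. Ring A is built on the finished chiral chain under neutral conditions. The ring carbons come from two-carbon pieces, so labelled or C2-, C4- and C6-substituted analogues are open by changing the alkyne or the cyclobutenone. Only silyl protection is used, which is removed in one operation.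

**Alternative 2:** Ring C is cut at C1–C2 and C5–C6. The forward step is a Diels–Alder reaction of ynoate A5, already esterified to the A–B fragment, with 1-methoxy-1,3-bis(trimethylsilyloxy)buta-1,3-diene A6. Acidic work-up expels methanol and silanol to give resorcylate A4. The merit is that the hindered benzoate is never formed by substitution or carbonylation, because the ester enters as a simple ynoate, and the diene polarity fixes the 2,4-dihydroxy-6-alkyl pattern. In that respect it is better than the chosen plan. The weak points are these. A β-alkyl ynoate is a sluggish dienophile and needs heat, which the labile diene tolerates poorly. The propargylic methylene of A5 next to an acyloxy carbon invites isomerisation to an allene and elimination. The key step is run on the most advanced material, so a failure costs the whole sequence. Ring A must still be obtained separately, and three benzyl ethers need hydrogenolysis. The chosen plan uses one monomer twice and puts its ring-forming risk early, on cheap material.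

**Alternative 3:** Ring C is cut at C1–C6 and C2–C3. Dipentenyl malonate A8 adds to enone A9 in a Michael reaction, the methyl ketone closes onto one ester in a Claisen cyclisation, and N-bromosuccinimide dehydrogenates the dione ester to resorcylate A7. The merits are cheap reagents, no transition metal, no carbon monoxide and no special alkyne. The pentenyl ester is also a masked (R)-3-hydroxybutanoate. The weak points are several. Alkoxide base invites transesterification and vinylogous elimination of the silyloxy group of A9. The brominating oxidant can attack the terminal alkene and the electron-rich product ring. One chiral alcohol unit of A8 is lost. After A7 the alkene must still be cleaved to the acid in the presence of a resorcinol, two more esters formed and ring A made separately. It is clearly the longest road, and the chosen plan is preferred despite its less common reagents.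

Key step: step 7

Assumption: (triisopropylsilyloxy)ethyne 13 is taken to be isolable and stable to about 110 °C without 1,3-silyl shift, as its 2-alkyl homologues are.

## Steps

Step 1
Reactants: 1 methyl (R)-3-hydroxybutanoate
Product: 2 methyl (R)-3-(tert-butyldimethylsilyloxy)butanoate
Conditions: TBSCl, imidazole, DMF, 0 °C → rt
Reagents that add atoms: tert-butyldimethylsilyl chloride, CC(C)(C)[Si](C)(C)Cl
Why: Standard O-silylation of a secondary alcohol; the carbinol C–O bond is untouched, so the R configuration is kept.

Step 2
Reactants: 2 methyl (R)-3-(tert-butyldimethylsilyloxy)butanoate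
Product: 3 (R)-3-(tert-butyldimethylsilyloxy)butanoic acid
Conditions: LiOH·H2O, THF/H2O, 0 °C → rt; cold aq. HCl to pH 3–4
Reagents that add atoms: lithium hydroxide, [Li+].[OH-]
Why: Saponification by acyl–oxygen cleavage; at 0 °C to room temperature the β-silyloxy group should not eliminate and the stereocentre is not involved.

Step 3
Reactants: 3 (R)-3-(tert-butyldimethylsilyloxy)butanoic acid; 4 (R)-pent-4-yn-2-ol
Product: 5 (R)-pent-4-yn-2-yl (R)-3-(tert-butyldimethylsilyloxy)butanoate
Conditions: EDC·HCl, DMAP (cat.), CH2Cl2, 0 °C → rt
Reagents that add atoms: none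
Why: Steglich-type carbodiimide esterification; the new bond is acyl–oxygen, so both carbinol centres keep their R configuration.

Step 4
Reactants: 5 (R)-pent-4-yn-2-yl (R)-3-(tert-butyldimethylsilyloxy)butanoate; 6 trichloroacetyl chloride
Product: 8 (R)-1-(4,4-dichloro-3-oxocyclobut-1-en-1-yl)propan-2-yl (R)-3-(tert-butyldimethylsilyloxy)butanoate, via dichloroketene 7 (not isolated)
Conditions: zinc–copper couple, Et2O/DME, slow addition of 6, rt → 35 °C
Reagents that add atoms: none
Why: Zinc dechlorination of 6 gives dichloroketene, which adds [2+2] to the terminal alkyne with its carbonyl carbon bonding to the CH terminus, placing the chain on C3; DME ties up ZnCl2 so the silyl ether and ester should survive.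

Step 5
Reactants: 8 (R)-1-(4,4-dichloro-3-oxocyclobut-1-en-1-yl)propan-2-yl (R)-3-(tert-butyldimethylsilyloxy)butanoate
Product: 9 (R)-1-(3-oxocyclobut-1-en-1-yl)propan-2-yl (R)-3-(tert-butyldimethylsilyloxy)butanoate
Conditions: Zn dust, AcOH, TMEDA, EtOH, 0 °C
Reagents that add atoms: none
Why: Buffered zinc reduction removes both α-chlorines of a 4,4-dichlorocyclobutenone without touching the enone double bond; the cold, near-neutral medium should avoid vinylogous elimination of the acyloxy group.

Step 6
Reactants: 10 acetylene
Product: 13 (triisopropylsilyloxy)ethyne, via lithium acetylide 11 (not isolated), via lithium ethynolate 12 (not isolated)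
Conditions: n-BuLi, THF (excess 10), −78 °C; LiOOt-Bu (from t-BuOOH and LiN(SiMe3)2), −78 → 0 °C; TIPSOTf, −78 °C → rt
Reagents that add atoms: tert-butyl hydroperoxide, CC(C)(C)OO; triisopropylsilyl trifluoromethanesulfonate, CC(C)[Si](C(C)C)(C(C)C)OS(=O)(=O)C(F)(F)F
Why: Oxidation of a lithium acetylide by lithium tert-butyl peroxide to the ynolate and O-silylation by a bulky silyl triflate is the standard route to 1-silyloxyalkynes; the bulk of the triisopropylsilyl group should direct silylation to oxygen, not carbon.

Step 7
Reactants: 9 (R)-1-(3-oxocyclobut-1-en-1-yl)propan-2-yl (R)-3-(tert-butyldimethylsilyloxy)butanoate; 13 (triisopropylsilyloxy)ethyne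
Product: 18 (R)-1-[3-hydroxy-5-(triisopropylsilyloxy)phenyl]propan-2-yl (R)-3-(tert-butyldimethylsilyloxy)butanoate, via vinylketene 14 (not isolated), via 4-vinylcyclobutenone 15 (not isolated), via dienylketene 16 (not isolated), via cyclohexa-2,4-dienone 17 (not isolated)
Conditions: 13 (1.5 equiv), toluene (0.1 M), 80 °C, then 110 °C, argon
Reagents that add atoms: none
Why: Danheiser benzannulation: at about 80 °C cyclobutenone 9 opens by 4π electrocyclic cleavage of its C1–C4 bond to vinylketene 14, which adds the ynol ether [2+2] to give 15; a second 4π opening gives dienylketene 16. Ring A is closed by 6π electrocyclisation of 16, joining the ketene carbon to the terminal methylene, and dienone 17 tautomerises to phenol 18. The closest known reaction type is the benzannulation of 3-alkylcyclobutenones with 1-(triisopropylsilyloxy)-1-alkynes and with alkoxyalkynes; here the alkyne simply lacks a C2 substituent. No lasting stereocentre is formed, since the sp3 ring carbon of 15 is lost on ring opening. The selectivity needed is the regiochemistry of the [2+2] step: the carbon β to oxygen in 13 is the nucleophilic end and bonds to the electrophilic ketene carbon, which places the two oxygens 1,3 to each other and both meta to the chain. The second need is chemoselectivity for alkyne capture over acylation of the product phenol by the ketene, which the excess of 13 and moderate dilution should secure. The conditions are neutral, so the ester, the silyl ether and both R centres should pass through unchanged.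

Step 8
Reactants: 18 (R)-1-[3-hydroxy-5-(triisopropylsilyloxy)phenyl]propan-2-yl (R)-3-(tert-butyldimethylsilyloxy)butanoate
Product: 19 (R)-1-[3,5-bis(triisopropylsilyloxy)phenyl]propan-2-yl (R)-3-(tert-butyldimethylsilyloxy)butanoate
Conditions: TIPSCl, imidazole, DMF, rt
Reagents that add atoms: triisopropylsilyl chloride, CC(C)[Si](Cl)(C(C)C)C(C)C
Why: Routine silylation of a phenol; it makes the two ring oxygens identical, so C2 and C6 become equivalent for the later iodination.

Step 9
Reactants: 19 (R)-1-[3,5-bis(triisopropylsilyloxy)phenyl]propan-2-yl (R)-3-(tert-butyldimethylsilyloxy)butanoate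
Product: 20 (R)-1-[3,5-bis(triisopropylsilyloxy)phenyl]propan-2-yl (R)-3-hydroxybutanoate
Conditions: aq. HF (48%), MeCN, 0 °C → rt (one half of 19)
Reagents that add atoms: none
Why: Under acidic fluoride an alkyl tert-butyldimethylsilyl ether is cleaved much faster than an aryl silyl ether, and the bulkier aryl triisopropylsilyl ethers should be left; the medium is non-nucleophilic, so the ester should not exchange.

Step 10
Reactants: 19 (R)-1-[3,5-bis(triisopropylsilyloxy)phenyl]propan-2-yl (R)-3-(tert-butyldimethylsilyloxy)butanoate
Product: 21 (R)-1-[2-iodo-3,5-bis(triisopropylsilyloxy)phenyl]propan-2-yl (R)-3-(tert-butyldimethylsilyloxy)butanoate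
Conditions: NIS (1.0 equiv), CF3CO2H (cat.), MeCN, 0 °C → rt, dark (other half of 19)
Reagents that add atoms: N-iodosuccinimide, O=C1CCC(=O)N1I
Why: Electrophilic iodination of a resorcinol diether goes ortho to one oxygen and para to the other; C4 lies between two triisopropylsilyloxy groups and is blocked, and C2 and C6 are equivalent, so one mono-iodide is expected.

Step 11
Reactants: 21 (R)-1-[2-iodo-3,5-bis(triisopropylsilyloxy)phenyl]propan-2-yl (R)-3-(tert-butyldimethylsilyloxy)butanoate; 20 (R)-1-[3,5-bis(triisopropylsilyloxy)phenyl]propan-2-yl (R)-3-hydroxybutanoate; 22 carbon monoxide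
Product: 23 (R)-4-{[(R)-1-[3,5-bis(triisopropylsilyloxy)phenyl]propan-2-yl]oxy}-4-oxobutan-2-yl 2-[(R)-2-{[(R)-3-(tert-butyldimethylsilyloxy)butanoyl]oxy}propyl]-4,6-bis(triisopropylsilyloxy)benzoate
Conditions: CO (1 atm), Pd(OAc)2 (cat.), Xantphos, Et3N, DMAP (cat.), toluene, 80 °C; 20 in slight excess
Reagents that add atoms: none
Why: Alkoxycarbonylation of an aryl iodide: oxidative addition to zerovalent palladium, CO insertion and alcoholysis of the aroylpalladium species by the secondary alcohol; the carbinol C–O bond of 20 is not broken, so the R configuration is retained, and the hindered benzoate is formed without acyl substitution on a free acid.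

Step 12
Reactants: 23 (R)-4-{[(R)-1-[3,5-bis(triisopropylsilyloxy)phenyl]propan-2-yl]oxy}-4-oxobutan-2-yl 2-[(R)-2-{[(R)-3-(tert-butyldimethylsilyloxy)butanoyl]oxy}propyl]-4,6-bis(triisopropylsilyloxy)benzoate
Product: 24 Hansforester J, (R)-4-{[(R)-1-(3,5-dihydroxyphenyl)propan-2-yl]oxy}-4-oxobutan-2-yl 2,4-dihydroxy-6-[(R)-2-{[(R)-3-hydroxybutanoyl]oxy}propyl]benzoate
Conditions: Bu4NF, AcOH (1:1), THF, 0 °C → rt
Reagents that add atoms: none
Why: Buffered fluoride cleaves aryl silyl ethers quickly and the secondary alkyl silyl ether more slowly; the acetic acid keeps phenoxide and fluoride basicity low, so the β-aroyloxy ester should not eliminate.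

## Compound list

1 | methyl (R)-3-hydroxybutanoate | C[C@@H](O)CC(=O)OC | starting material
2 | methyl (R)-3-(tert-butyldimethylsilyloxy)butanoate | C[C@@H](O[Si](C)(C)C(C)(C)C)CC(=O)OC | intermediate
3 | (R)-3-(tert-butyldimethylsilyloxy)butanoic acid | C[C@@H](O[Si](C)(C)C(C)(C)C)CC(=O)O | intermediate
4 | (R)-pent-4-yn-2-ol | C#CC[C@@H](C)O | starting material
5 | (R)-pent-4-yn-2-yl (R)-3-(tert-butyldimethylsilyloxy)butanoate | C#CC[C@@H](C)OC(=O)C[C@@H](C)O[Si](C)(C)C(C)(C)C | intermediate
6 | trichloroacetyl chloride | ClC(=O)C(Cl)(Cl)Cl | starting material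
7 | dichloroketene | O=C=C(Cl)Cl | intermediate
8 | (R)-1-(4,4-dichloro-3-oxocyclobut-1-en-1-yl)propan-2-yl (R)-3-(tert-butyldimethylsilyloxy)butanoate | O=C1C=C(C[C@@H](C)OC(=O)C[C@@H](C)O[Si](C)(C)C(C)(C)C)C1(Cl)Cl | intermediate
9 | (R)-1-(3-oxocyclobut-1-en-1-yl)propan-2-yl (R)-3-(tert-butyldimethylsilyloxy)butanoate | O=C1C=C(C[C@@H](C)OC(=O)C[C@@H](C)O[Si](C)(C)C(C)(C)C)C1 | intermediate
10 | acetylene | C#C | starting material
11 | lithium acetylide | [Li+].[C-]#C | intermediate
12 | lithium ethynolate | [Li+].[O-]C#C | intermediate
13 | (triisopropylsilyloxy)ethyne | C#CO[Si](C(C)C)(C(C)C)C(C)C | intermediate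
14 | vinylketene, (R)-4-methylidene-6-oxohex-5-en-2-yl (R)-3-(tert-butyldimethylsilyloxy)butanoate | O=C=CC(=C)C[C@@H](C)OC(=O)C[C@@H](C)O[Si](C)(C)C(C)(C)C | intermediate
15 | 4-vinylcyclobutenone, (R)-4-[4-oxo-2-(triisopropylsilyloxy)cyclobut-2-en-1-yl]pent-4-en-2-yl (R)-3-(tert-butyldimethylsilyloxy)butanoate (ring carbon C1 unassigned) | O=C1C=C(O[Si](C(C)C)(C(C)C)C(C)C)C1C(=C)C[C@@H](C)OC(=O)C[C@@H](C)O[Si](C)(C)C(C)(C)C | intermediate
16 | dienylketene, (R)-4-methylidene-8-oxo-6-(triisopropylsilyloxy)octa-5,7-dien-2-yl (R)-3-(tert-butyldimethylsilyloxy)butanoate | O=C=CC(O[Si](C(C)C)(C(C)C)C(C)C)=CC(=C)C[C@@H](C)OC(=O)C[C@@H](C)O[Si](C)(C)C(C)(C)C | intermediate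
17 | cyclohexa-2,4-dienone, (R)-1-[5-oxo-3-(triisopropylsilyloxy)cyclohexa-1,3-dien-1-yl]propan-2-yl (R)-3-(tert-butyldimethylsilyloxy)butanoate | O=C1C=C(O[Si](C(C)C)(C(C)C)C(C)C)C=C(C[C@@H](C)OC(=O)C[C@@H](C)O[Si](C)(C)C(C)(C)C)C1 | intermediate
18 | (R)-1-[3-hydroxy-5-(triisopropylsilyloxy)phenyl]propan-2-yl (R)-3-(tert-butyldimethylsilyloxy)butanoate | C[C@@H](O[Si](C)(C)C(C)(C)C)CC(=O)O[C@H](C)Cc1cc(O)cc(O[Si](C(C)C)(C(C)C)C(C)C)c1 | intermediate
19 | (R)-1-[3,5-bis(triisopropylsilyloxy)phenyl]propan-2-yl (R)-3-(tert-butyldimethylsilyloxy)butanoate | C[C@@H](O[Si](C)(C)C(C)(C)C)CC(=O)O[C@H](C)Cc1cc(O[Si](C(C)C)(C(C)C)C(C)C)cc(O[Si](C(C)C)(C(C)C)C(C)C)c1 | intermediate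
20 | (R)-1-[3,5-bis(triisopropylsilyloxy)phenyl]propan-2-yl (R)-3-hydroxybutanoate | C[C@@H](O)CC(=O)O[C@H](C)Cc1cc(O[Si](C(C)C)(C(C)C)C(C)C)cc(O[Si](C(C)C)(C(C)C)C(C)C)c1 | intermediate
21 | (R)-1-[2-iodo-3,5-bis(triisopropylsilyloxy)phenyl]propan-2-yl (R)-3-(tert-butyldimethylsilyloxy)butanoate | C[C@@H](O[Si](C)(C)C(C)(C)C)CC(=O)O[C@H](C)Cc1cc(O[Si](C(C)C)(C(C)C)C(C)C)cc(O[Si](C(C)C)(C(C)C)C(C)C)c1I | intermediate
22 | carbon monoxide | [C-]#[O+] | starting material
23 | (R)-4-{[(R)-1-[3,5-bis(triisopropylsilyloxy)phenyl]propan-2-yl]oxy}-4-oxobutan-2-yl 2-[(R)-2-{[(R)-3-(tert-butyldimethylsilyloxy)butanoyl]oxy}propyl]-4,6-bis(triisopropylsilyloxy)benzoate | C[C@H](Cc1cc(O[Si](C(C)C)(C(C)C)C(C)C)cc(O[Si](C(C)C)(C(C)C)C(C)C)c1)OC(=O)C[C@@H](C)OC(=O)c1c(O[Si](C(C)C)(C(C)C)C(C)C)cc(O[Si](C(C)C)(C(C)C)C(C)C)cc1C[C@@H](C)OC(=O)C[C@@H](C)O[Si](C)(C)C(C)(C)C | intermediate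
24 | Hansforester J | C[C@H](Cc1cc(O)cc(O)c1)OC(=O)C[C@@H](C)OC(=O)c1c(O)cc(O)cc1C[C@@H](C)OC(=O)C[C@@H](C)O | target

## Step count and risks

Total: 12 steps. Longest linear sequence: 10 steps (1, 2, 3, 4, 5, 7, 8, 9 or 10, 11, 12).

**Step 7 (key step).** The vinylketene may acylate the product phenol instead of adding the alkyne, and such aryl esters cannot be saponified here because of the other esters. The unsubstituted ynol ether may also polymerise or shift its silyl group to carbon on heating, and the second electrocyclic stage may stall at 80 °C. Fallback: the benzannulation is given up and the same ring is bought. 5-Bromoresorcinol is silylated to 1-bromo-3,5-bis(triisopropylsilyloxy)benzene F1. Its Grignard reagent opens (R)-propylene oxide at the methylene carbon under CuI catalysis to give (R)-1-[3,5-bis(triisopropylsilyloxy)phenyl]propan-2-ol F2. Carbodiimide esterification of F2 with acid 3 returns to the route at 19.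

**Step 6.** Lithium acetylide can disproportionate to the dilithium salt on warming before it is oxidised, and the unhindered carbon of the parent ynolate may be silylated in competition with oxygen, giving a silylketene. Fallback: (trimethylsilyl)acetylene, whose lithium salt is stable and has one acidic site, is oxidised and O-silylated in the same way to 1-(triisopropylsilyloxy)-2-(trimethylsilyl)ethyne F3. Benzannulation of F3 with cyclobutenone 9 gives (R)-1-[3-hydroxy-4-(trimethylsilyl)-5-(triisopropylsilyloxy)phenyl]propan-2-yl (R)-3-(tert-butyldimethylsilyloxy)butanoate F4. Ipso-protodesilylation of this electron-rich arylsilane with CF3CO2H in CH2Cl2 at 0 °C returns to the route at 18.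

**Step 11.** Capture of the doubly ortho-substituted aroylpalladium species by a secondary alcohol used near 1:1 may be slow, so reduction of the iodide or catalyst decay may win. The amine base at 80 °C may also cause β-elimination of the new aroyloxy group. Fallback: carbonylation and esterification are separated. Iodide 21 is hydroxycarbonylated (CO, water, Pd(OAc)2, Xantphos, Et3N, dioxane) to 2-[(R)-2-{[(R)-3-(tert-butyldimethylsilyloxy)butanoyl]oxy}propyl]-4,6-bis(triisopropylsilyloxy)benzoic acid F5, since water captures the hindered acyl species easily. F5 is converted under neutral conditions with 1-chloro-N,N,2-trimethylprop-1-en-1-amine to the acid chloride F6. F6 acylates alcohol 20 (pyridine, DMAP, CH2Cl2) with retention and returns to the route at 23.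

**Step 4.** ZnCl2 and the acid chloride may cleave or acylate the alkyl silyl ether, and dichloroketene may oligomerise faster than it adds to an unactivated alkyne. Fallback: alkyne 5 is treated with the keteniminium salt made from N,N-dimethylacetamide, Tf2O and 2,4,6-collidine. The [2+2] adduct, the cyclobuteniminium triflate F7, is hydrolysed with aqueous NaHCO3 and returns to the route directly at 9, bypassing 8 and the zinc reduction.

**Step 12.** Fluoride may act as a base and eliminate the arenecarboxylate from fragment B, or the alkyl silyl ether may be removed incompletely under the buffered conditions. Fallback: the deprotection is staged with two orthogonal reagents. Aqueous HF in MeCN (as in step 9) first removes only the alkyl silyl ether of 23 to give the tetrakis(triisopropylsilyl) ether of Hansforester J, F8. The four aryl silyl ethers are then cleaved with KHF2 in MeOH/THF, a weakly acidic fluoride source selective for phenolic silyl ethers, which returns to the route at 24.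

## Further compounds

F1 | step 7 | 1-bromo-3,5-bis(triisopropylsilyloxy)benzene | Brc1cc(O[Si](C(C)C)(C(C)C)C(C)C)cc(O[Si](C(C)C)(C(C)C)C(C)C)c1
F2 | step 7 | (R)-1-[3,5-bis(triisopropylsilyloxy)phenyl]propan-2-ol | C[C@@H](O)Cc1cc(O[Si](C(C)C)(C(C)C)C(C)C)cc(O[Si](C(C)C)(C(C)C)C(C)C)c1
F3 | step 6 | 1-(triisopropylsilyloxy)-2-(trimethylsilyl)ethyne | C[Si](C)(C)C#CO[Si](C(C)C)(C(C)C)C(C)C
F4 | step 6 | (R)-1-[3-hydroxy-4-(trimethylsilyl)-5-(triisopropylsilyloxy)phenyl]propan-2-yl (R)-3-(tert-butyldimethylsilyloxy)butanoate | C[C@@H](O[Si](C)(C)C(C)(C)C)CC(=O)O[C@H](C)Cc1cc(O)c([Si](C)(C)C)c(O[Si](C(C)C)(C(C)C)C(C)C)c1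
F5 | step 11 | 2-[(R)-2-{[(R)-3-(tert-butyldimethylsilyloxy)butanoyl]oxy}propyl]-4,6-bis(triisopropylsilyloxy)benzoic acid | C[C@@H](O[Si](C)(C)C(C)(C)C)CC(=O)O[C@H](C)Cc1cc(O[Si](C(C)C)(C(C)C)C(C)C)cc(O[Si](C(C)C)(C(C)C)C(C)C)c1C(=O)O
F6 | step 11 | 2-[(R)-2-{[(R)-3-(tert-butyldimethylsilyloxy)butanoyl]oxy}propyl]-4,6-bis(triisopropylsilyloxy)benzoyl chloride | C[C@@H](O[Si](C)(C)C(C)(C)C)CC(=O)O[C@H](C)Cc1cc(O[Si](C(C)C)(C(C)C)C(C)C)cc(O[Si](C(C)C)(C(C)C)C(C)C)c1C(=O)Cl
F7 | step 4 | N,N-dimethyl-3-[(R)-2-{[(R)-3-(tert-butyldimethylsilyloxy)butanoyl]oxy}propyl]cyclobut-2-en-1-iminium trifluoromethanesulfonate | C[N+](C)=C1C=C(C[C@@H](C)OC(=O)C[C@@H](C)O[Si](C)(C)C(C)(C)C)C1.[O-]S(=O)(=O)C(F)(F)F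
F8 | step 12 | (R)-4-{[(R)-1-[3,5-bis(triisopropylsilyloxy)phenyl]propan-2-yl]oxy}-4-oxobutan-2-yl 2-[(R)-2-{[(R)-3-hydroxybutanoyl]oxy}propyl]-4,6-bis(triisopropylsilyloxy)benzoate | C[C@H](Cc1cc(O[Si](C(C)C)(C(C)C)C(C)C)cc(O[Si](C(C)C)(C(C)C)C(C)C)c1)OC(=O)C[C@@H](C)OC(=O)c1c(O[Si](C(C)C)(C(C)C)C(C)C)cc(O[Si](C(C)C)(C(C)C)C(C)C)cc1C[C@@H](C)OC(=O)C[C@@H](C)O
A1 | alternative 1 | tetra-O-benzyl O-(tert-butyldimethylsilyl) Hansforester J | C[C@H](Cc1cc(OCc2ccccc2)cc(OCc2ccccc2)c1)OC(=O)C[C@@H](C)OC(=O)c1c(OCc2ccccc2)cc(OCc2ccccc2)cc1C[C@@H](C)OC(=O)C[C@@H](C)O[Si](C)(C)C(C)(C)C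
A2 | alternative 1 | (R)-1-[3,5-bis(benzyloxy)-2-iodophenyl]propan-2-yl (R)-3-(tert-butyldimethylsilyloxy)butanoate | C[C@@H](O[Si](C)(C)C(C)(C)C)CC(=O)O[C@H](C)Cc1cc(OCc2ccccc2)cc(OCc2ccccc2)c1I
A3 | alternative 1 | (R)-1-[3,5-bis(benzyloxy)phenyl]propan-2-yl (R)-3-hydroxybutanoate | C[C@@H](O)CC(=O)O[C@H](C)Cc1cc(OCc2ccccc2)cc(OCc2ccccc2)c1
A4 | alternative 2 | tri-O-benzyl Hansforester J with both ring C phenols free | C[C@H](Cc1cc(OCc2ccccc2)cc(OCc2ccccc2)c1)OC(=O)C[C@@H](C)OC(=O)c1c(O)cc(O)cc1C[C@@H](C)OC(=O)C[C@@H](C)OCc1ccccc1
A5 | alternative 2 | (R)-4-{[(R)-1-[3,5-bis(benzyloxy)phenyl]propan-2-yl]oxy}-4-oxobutan-2-yl (R)-5-{[(R)-3-(benzyloxy)butanoyl]oxy}hex-2-ynoate | C[C@H](Cc1cc(OCc2ccccc2)cc(OCc2ccccc2)c1)OC(=O)C[C@@H](C)OC(=O)C#CC[C@@H](C)OC(=O)C[C@@H](C)OCc1ccccc1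
A6 | alternative 2 | 1-methoxy-1,3-bis(trimethylsilyloxy)buta-1,3-diene | C=C(O[Si](C)(C)C)C=C(OC)O[Si](C)(C)C
A7 | alternative 3 | (R)-pent-4-en-2-yl 2,4-dihydroxy-6-[(R)-2-(tert-butyldimethylsilyloxy)propyl]benzoate | C=CC[C@@H](C)OC(=O)c1c(O)cc(O)cc1C[C@@H](C)O[Si](C)(C)C(C)(C)C
A8 | alternative 3 | di[(R)-pent-4-en-2-yl] malonate | C=CC[C@@H](C)OC(=O)CC(=O)O[C@H](C)CC=C
A9 | alternative 3 | (R,E)-6-(tert-butyldimethylsilyloxy)hept-3-en-2-one | CC(=O)/C=C/C[C@@H](C)O[Si](C)(C)C(C)(C)C
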